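## Retrosynthetic overview

1. Target 13 ⇐ chalcone 12 (ring C, O1–C2 bond, enzymatic oxa-Michael sets 2S) ⇐ triketo ester 11 (ring A, C–C bond by Claisen cyclisation) ⇐ acyl-pyranone 10. Rings A and C are both made in one pot from 10, and the pyranone ring is sacrificed.
2. 10 ⇐ triacetic acid lactone 8 (as its dianion) + cinnamoyl Weinreb amide 7 (C–C acylation).
3. 7 ⇐ aryl iodide 5 (as arylzinc) + allylic acetate 2 (Negishi allyl–aryl coupling, E retained).
4. 5 ⇐ 4-hydroxy-3-iodobenzaldehyde 3 (silylation, Wittig); 2 ⇐ geranyl acetate 1 (site-selective hydration).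
5. Ring order: ring B is bought, then ring A, then ring C.

Assumption: recombinant chalcone isomerase (Medicago sativa enzyme expressed in E. coli) is treated as an obtainable catalyst and not as a synthetic step.

## Route

Step 1
Reactants: 1 geranyl acetate
Product: 2 (2E)-7-hydroxy-3,7-dimethyloct-2-en-1-yl acetate
Conditions: Co(acac)2 (10 mol %), PhSiH3, O2 (1 atm), THF, rt
Reagents that add atoms: dioxygen, O=O
Why: Mukaiyama hydration transfers a hydrogen atom to the electron-rich, unhindered 6,7-alkene (the 2,3-alkene is deactivated by the allylic acetate), and O2 capture of the tertiary radical gives the Markovnikov tertiary alcohol while the E-2,3-alkene is untouched.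

Step 2
Reactants: 3 4-hydroxy-3-iodobenzaldehyde
Product: 4 4-[(tert-butyldimethylsilyl)oxy]-3-iodobenzaldehyde
Conditions: TBSCl, imidazole, DMF, rt
Reagents that add atoms: tert-butyldimethylsilyl chloride, CC(C)(C)[Si](C)(C)Cl
Why: Imidazole-promoted O-silylation masks the acidic phenol that would quench the arylzinc and the pyranone dianion later, and the aryl silyl ether is removed by methoxide in step 6 without a separate step.

Step 3
Reactants: 4 4-[(tert-butyldimethylsilyl)oxy]-3-iodobenzaldehyde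
Product: 5 (2E)-3-{4-[(tert-butyldimethylsilyl)oxy]-3-iodophenyl}-N-methoxy-N-methylprop-2-enamide
Conditions: Ph3P=CHC(O)N(OMe)Me, toluene, 80 °C
Reagents that add atoms: N-methoxy-N-methyl-2-(triphenylphosphoranylidene)acetamide, CON(C)C(=O)C=P(c1ccccc1)(c1ccccc1)c1ccccc1
Why: Wittig olefination with a stabilised amide ylide under neutral conditions gives the E-enamide selectively and leaves the aryl iodide and the silyl ether intact.

Step 4
Reactants: 5 (2E)-3-{4-[(tert-butyldimethylsilyl)oxy]-3-iodophenyl}-N-methoxy-N-methylprop-2-enamide; 2 (2E)-7-hydroxy-3,7-dimethyloct-2-en-1-yl acetate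
Product: 7 (2E)-3-{4-[(tert-butyldimethylsilyl)oxy]-3-[(2E)-7-hydroxy-3,7-dimethyloct-2-en-1-yl]phenyl}-N-methoxy-N-methylprop-2-enamide, via arylzinc iodide 6 (not isolated)
Conditions: activated Zn dust, LiCl, THF, 50 °C; then 2 (0.75 equiv), Pd(PPh3)4 (5 mol %), THF, 50 °C
Reagents that add atoms: none
Why: LiCl-assisted zinc insertion into the aryl C–I bond gives an arylzinc that tolerates the Weinreb amide, the silyl ether and the free tertiary alcohol, and the Negishi allyl–aryl coupling through the π-allylpalladium complex of 2 joins the aryl group to the unsubstituted allyl terminus with retention of the E geometry.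

Step 5
Reactants: 8 4-hydroxy-6-methyl-2H-pyran-2-one (triacetic acid lactone); 7 (2E)-3-{4-[(tert-butyldimethylsilyl)oxy]-3-[(2E)-7-hydroxy-3,7-dimethyloct-2-en-1-yl]phenyl}-N-methoxy-N-methylprop-2-enamide
Product: 10 6-[(3E)-4-{4-[(tert-butyldimethylsilyl)oxy]-3-[(2E)-7-hydroxy-3,7-dimethyloct-2-en-1-yl]phenyl}-2-oxobut-3-en-1-yl]-4-hydroxy-2H-pyran-2-one, via dilithio pyranone dianion 9 (not isolated)
Conditions: 8 (3 equiv), LiN(iPr)2 (6.2 equiv, commercial solution), THF–DMPU, −78 °C; then 7, −78 → 0 °C; aq. HCl to pH 3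
Reagents that add atoms: none
Why: Acylation of the 6-methyl carbanion of the triacetic acid lactone dianion (polyketide dianion acylation) by the Weinreb amide stops at the chelated tetrahedral adduct, so the ketone appears only on acidic work-up without over-addition or conjugate addition, and the surplus dianion takes up the tertiary OH proton.

Step 6
Reactants: 10 6-[(3E)-4-{4-[(tert-butyldimethylsilyl)oxy]-3-[(2E)-7-hydroxy-3,7-dimethyloct-2-en-1-yl]phenyl}-2-oxobut-3-en-1-yl]-4-hydroxy-2H-pyran-2-one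
Product: 13 (2S)-5,7-dihydroxy-2-{4-hydroxy-3-[(2E)-7-hydroxy-3,7-dimethyloct-2-en-1-yl]phenyl}-2,3-dihydro-4H-chromen-4-one, via triketo methyl ester 11 (not isolated), via chalcone 12 (not isolated)
Conditions: NaOMe (10 equiv), dry degassed MeOH, Ar, 0 °C → rt; then AcOH (10 equiv), 0 °C, diluted at once into HEPES buffer pH 7.5–DMSO (9:1) containing chalcone isomerase (recombinant, Medicago sativa), 15 °C
Reagents that add atoms: none
Why: Proposed new method: methoxide opens the 2-pyranone to triketo methyl ester 11, whose doubly enolised tricarbonyl chain aromatises under strongly basic non-aqueous conditions by C6-to-C1 Claisen acylation to ring A (closest known type: biomimetic polyketide Claisen cyclisation of 3,5,7-triketo esters and 6-(2-oxoalkyl)-4-hydroxy-2-pyranones to acylphloroglucinols in methanolic alkoxide, which also cleaves the aryl silyl ether), and the product stays ring-opened as the chalcone polyphenoxide 12 until fast neutralisation hands it to chalcone isomerase, which closes ring C by 6-endo oxa-Michael addition to give the 2S centre exactly as it does for naringenin chalcone (closest known type: enzymatic cyclisation of 2',4',6'-trihydroxychalcones, with the extra alkyl chain on ring B assumed to be tolerated), while the uncatalysed closure at pH 7.5 is orders of magnitude slower.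

## Compound list

1 | geranyl acetate | CC(=O)OC/C=C(\C)CCC=C(C)C | starting material
2 | (2E)-7-hydroxy-3,7-dimethyloct-2-en-1-yl acetate | CC(=O)OC/C=C(\C)CCCC(C)(C)O | intermediate
3 | 4-hydroxy-3-iodobenzaldehyde | O=Cc1ccc(O)c(I)c1 | starting material
4 | 4-[(tert-butyldimethylsilyl)oxy]-3-iodobenzaldehyde | O=Cc1ccc(O[Si](C)(C)C(C)(C)C)c(I)c1 | intermediate
5 | (2E)-3-{4-[(tert-butyldimethylsilyl)oxy]-3-iodophenyl}-N-methoxy-N-methylprop-2-enamide | CON(C)C(=O)/C=C/c1ccc(O[Si](C)(C)C(C)(C)C)c(I)c1 | intermediate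
6 | arylzinc iodide of 5 (iodozincio group in place of iodine) | CON(C)C(=O)/C=C/c1ccc(O[Si](C)(C)C(C)(C)C)c([Zn]I)c1 | intermediate (not isolated)
7 | (2E)-3-{4-[(tert-butyldimethylsilyl)oxy]-3-[(2E)-7-hydroxy-3,7-dimethyloct-2-en-1-yl]phenyl}-N-methoxy-N-methylprop-2-enamide | CON(C)C(=O)/C=C/c1ccc(O[Si](C)(C)C(C)(C)C)c(C/C=C(\C)CCCC(C)(C)O)c1 | intermediate
8 | 4-hydroxy-6-methyl-2H-pyran-2-one (triacetic acid lactone) | Cc1cc(O)cc(=O)o1 | starting material
9 | dilithio dianion of 8 (4-lithiooxy-6-lithiomethyl-2H-pyran-2-one) | [Li]Cc1cc(O[Li])cc(=O)o1 | intermediate (not isolated)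
10 | 6-[(3E)-4-{4-[(tert-butyldimethylsilyl)oxy]-3-[(2E)-7-hydroxy-3,7-dimethyloct-2-en-1-yl]phenyl}-2-oxobut-3-en-1-yl]-4-hydroxy-2H-pyran-2-one | O=C(Cc1cc(O)cc(=O)o1)/C=C/c1ccc(O[Si](C)(C)C(C)(C)C)c(C/C=C(\C)CCCC(C)(C)O)c1 | intermediate
11 | methyl (8E)-9-{4-[(tert-butyldimethylsilyl)oxy]-3-[(2E)-7-hydroxy-3,7-dimethyloct-2-en-1-yl]phenyl}-3,5,7-trioxonon-8-enoate | COC(=O)CC(=O)CC(=O)CC(=O)/C=C/c1ccc(O[Si](C)(C)C(C)(C)C)c(C/C=C(\C)CCCC(C)(C)O)c1 | intermediate (not isolated)
12 | (2E)-3-{4-hydroxy-3-[(2E)-7-hydroxy-3,7-dimethyloct-2-en-1-yl]phenyl}-1-(2,4,6-trihydroxyphenyl)prop-2-en-1-one | O=C(/C=C/c1ccc(O)c(C/C=C(\C)CCCC(C)(C)O)c1)c1c(O)cc(O)cc1O | intermediate (not isolated)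
13 | (2S)-5,7-dihydroxy-2-{4-hydroxy-3-[(2E)-7-hydroxy-3,7-dimethyloct-2-en-1-yl]phenyl}-2,3-dihydro-4H-chromen-4-one | C/C(=C\Cc1cc([C@@H]2CC(=O)c3c(O)cc(O)cc3O2)ccc1O)CCCC(C)(C)O | target

## Step count and risks

Total steps: 6. Longest linear sequence: 5 steps (3 → 4 → 5 → 7 → 10 → 13).

Most likely to fail, in order:

**Step 6.** The enzyme may turn the ring B-substituted chalcone over too slowly, so that uncatalysed closure erodes the enantiomeric purity. The fallback sets out from 10 and comes back at 13. The methoxide stage is run as before, the mixture is acidified, and chalcone 12 is left to close without enzyme (NaOAc, EtOH–H2O, rt) to racemic flavanone F1. F1 is resolved by preparative chiral chromatography on an amylose tris(3,5-dimethylphenylcarbamate) phase, which gives 13 directly. The (2R)-enantiomer F2 is re-opened to 12 with NaOMe in MeOH and sent through closure and separation again.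

**Step 5.** The triacetic acid lactone dianion is poorly soluble and may acylate sluggishly. The fallback sets out from 7 and comes back at 10. Commercial 2,2,6-trimethyl-4H-1,3-dioxin-4-one is C-acetylated (LiN(SiMe3)2, THF, −78 °C; AcCl) to keto-dioxinone F3. F3 is doubly deprotonated with LiN(iPr)2 and acylated at its terminal methyl by 7 to give diketo-dioxinone F4. Heating F4 in toluene at 110 °C expels acetone, and the resulting acylketene F5 lactonises through its 5-enol oxygen to pyranone 10.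

**Step 4.** Zinc insertion next to the bulky silyl ether may be slow, or the allylic acetate may ionise poorly. The fallback sets out from 5 and comes back at 7. Miyaura borylation of 5 (B2pin2, PdCl2(dppf), KOAc, dioxane, 80 °C) gives aryl pinacol boronate F6. F6 is then joined to acetate 2 in a Suzuki–Miyaura allyl–aryl coupling (Pd(PPh3)4, K2CO3, THF–H2O, 50 °C) to give 7.

## Further compounds

F1 | step 6 | racemic 5,7-dihydroxy-2-{4-hydroxy-3-[(2E)-7-hydroxy-3,7-dimethyloct-2-en-1-yl]phenyl}-2,3-dihydro-4H-chromen-4-one | C/C(=C\Cc1cc(C2CC(=O)c3c(O)cc(O)cc3O2)ccc1O)CCCC(C)(C)O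
F2 | step 6 | (2R)-5,7-dihydroxy-2-{4-hydroxy-3-[(2E)-7-hydroxy-3,7-dimethyloct-2-en-1-yl]phenyl}-2,3-dihydro-4H-chromen-4-one | C/C(=C\Cc1cc([C@H]2CC(=O)c3c(O)cc(O)cc3O2)ccc1O)CCCC(C)(C)O
F3 | step 5 | 2,2-dimethyl-6-(2-oxopropyl)-4H-1,3-dioxin-4-one | CC(=O)CC1=CC(=O)OC(C)(C)O1
F4 | step 5 | 6-[(5E)-6-{4-[(tert-butyldimethylsilyl)oxy]-3-[(2E)-7-hydroxy-3,7-dimethyloct-2-en-1-yl]phenyl}-2,4-dioxohex-5-en-1-yl]-2,2-dimethyl-4H-1,3-dioxin-4-one | CC1(C)OC(=O)C=C(CC(=O)CC(=O)/C=C/c2ccc(O[Si](C)(C)C(C)(C)C)c(C/C=C(\C)CCCC(C)(C)O)c2)O1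
F5 | step 5 | (8E)-9-{4-[(tert-butyldimethylsilyl)oxy]-3-[(2E)-7-hydroxy-3,7-dimethyloct-2-en-1-yl]phenyl}nona-1,8-diene-1,3,5,7-tetrone (acylketene) | O=C=CC(=O)CC(=O)CC(=O)/C=C/c1ccc(O[Si](C)(C)C(C)(C)C)c(C/C=C(\C)CCCC(C)(C)O)c1
F6 | step 4 | (2E)-3-{4-[(tert-butyldimethylsilyl)oxy]-3-(4,4,5,5-tetramethyl-1,3,2-dioxaborolan-2-yl)phenyl}-N-methoxy-N-methylprop-2-enamide | CON(C)C(=O)/C=C/c1ccc(O[Si](C)(C)C(C)(C)C)c(B2OC(C)(C)C(C)(C)O2)c1
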